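The readings were computed on assumed constants, and the scatter is random.

**The decision.** If E at a fixed time were a constant share of the charge, we could leave the grey run as planned and read its yield straight from the amber run. So, before charging, we test that share.

| setting | amber | blue | violet | red | grey |
|---|---|---|---|---|---|
| L | 0.400 M | 0.200 M | 0.400 M | 0.800 M | 1.80 M |
| E |  |  | 0.200 M |  |  |
| time |  |  |  |  | 69 min |

- amber run (time / min: [E] / M): 5.3: 0.0055; 16: 0.0285; 30: 0.0565; 48: 0.0793; 69: 0.0900
- blue run (time / min: [E] / M): 5.3: 8 × 10⁻⁴; 16: 0.0177; 30: 0.0374; 48: 0.0534; 69: 0.0560
- violet run (time / min: [E] / M): 5.3: 0.1788; 16: 0.1589; 30: 0.1473; 48: 0.1387; 69: 0.1238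
- red run (time / min: [E] / M): 5.3: 0.0070; 16: 0.0395; 30: 0.0840; 48: 0.1171; 69: 0.1387

(scatter of a reading: 0.001 M)

* the power of [L] that the first rate follows, about the charge of the amber run; measure it at two percent of L made into E (one fixed amount of E, the same in the runs compared)
* E in the grey run at 69 min, as a share of the L charged

- Overall: L -> E.
- Constant volume, constant temperature.
- Bound and free are read together.
- An order is taken over about fifteen percent of the charge, up and down.

**Two shares.** At 69 min the amber run holds 22.5 % of its charge as E. The red run, with twice that charge, holds 17.3 %, which is less than amber. Their ratio is 0.771. We call this the doubling factor, the part of the share at 69 min that survives one doubling of the charge. We freeze it as a constant and hold the blue run back as a test.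

**Our reckoning.** The grey charge lies 1.17 doublings above the red one, so we expect a share of 12.8 %, lower than red. Grey has 2.25 times the red charge but should make 1.66 times its E. We keep the charge, expecting the extra L to pay less.

**The forecast.** It gave an order of 0.45 and a grey share of 12 %, noting that “Doubling L multiplies the rate by only about 1.4”. Our share stands slightly above its value.

**The result.** The flask gives an order of 0.39 and a grey share of 12.4 %.

    L → J (0.06540 min⁻¹)
    J → E (0.1248 min⁻¹)
    E → Zo (0.02592 min⁻¹)
    2 L ⇌ L2, settled at all times (55.30 M⁻¹)

**Why it falls.** The grey share is this low because 2 L are tied up as L2, a fast pre-equilibrium, and E is lost to Zo: the same run gives 31.2 % without the tying up and 25.3 % without the loss. Measured from red, the grey run shows a doubling factor of 0.752, against our 0.771. Carried one doubling down from amber, our factor gives the blue run 29.2 %, and its reading at 69 min is lower, at 28.0 %.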